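**Retrosynthetic overview**
- The target, (13R)-8α,13-epoxy-2,3-secolabd-14-ene-2,3-dioic acid, is opened last from a cyclohexanone: ring A is kept as a temporary ring and cleaved oxidatively at C2–C3.
- Enabling feature: in the tetrahydropyran ring C (O, C8, C9, C11, C12, C13) the O–C13 and C8–C9 bonds lie 1,4 to each other. That is the retron of an oxa-Diels–Alder reaction between a C8 methyl ketone and a C9=C11–C12=C13 diene. Because C8–C9 is also a bond of carbocycle B, one intramolecular cycloaddition closes rings B and C together and sets C8, C9 and C13.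
- The cycloadduct C11=C12 double bond is removed by hydrogenation, so the C13 vinyl group is carried as CH2OBn and restored afterwards (oxidation, Wittig).
- The precursor is a trans-4,5-disubstituted cyclohexenone (C10, C5). It comes from an asymmetric Diels–Alder reaction of an (E)-enal made from 6-methylhept-5-en-2-one; the formyl group is then extended to the (1E,3Z)-diene by borylative olefination and Suzuki coupling.
- Ring order: A (temporary, step 2), then B and C together (step 7), then A opened (step 12).

Key step: step 7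

Remark: locants C1–C20 in the text are labdane locants of the target skeleton; α/β refer to the usual labdane orientation.
Assumption: the chromium salen catalyst is taken to select the face of enal 3 in the sense known for 2-substituted acroleins; it is written as the (R,R)-complex and the antipode would be used if the opposite sense were found.

Step 1
Reactants: 1 6-methylhept-5-en-2-one
Product: 3 (E)-2-methyl-6-oxohept-2-enal, via allylic alcohol 2 (not isolated)
Conditions: SeO2 (0.3 equiv), t-BuOOH, CH2Cl2, 25 °C; crude, then MnO2, CH2Cl2, 25 °C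
Reagents that add atoms: tert-butyl hydroperoxide, CC(C)(C)OO; selenium dioxide (catalytic oxygen carrier), O=[Se]=O
Why: Riley-type SeO2 allylic oxidation (ene reaction, then [2,3]-sigmatropic shift) should hydroxylate only the methyl group trans to the chain, and MnO2 oxidises only the allylic alcohol, so the (E)-enal geometry that later fixes the C5/C10 relationship is set here.

Step 2
Reactants: 3 (E)-2-methyl-6-oxohept-2-enal; 4 (E)-3-(tert-butyldimethylsilyloxy)-N,N-dimethylbuta-1,3-dien-1-amine
Product: 6 (1R,6S)-1-methyl-4-oxo-6-(3-oxobutyl)cyclohex-2-ene-1-carbaldehyde, via amino silyl enol ether cycloadduct 5 (not isolated)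
Conditions: (R,R)-(salen)CrSbF6, i.e. [(R,R)-N,N'-bis(3,5-di-tert-butylsalicylidene)-1,2-cyclohexanediaminato]chromium hexafluoroantimonate (5 mol %), 4 Å MS, CH2Cl2, −40 °C; then AcCl, −78 → 25 °C
Reagents that add atoms: none
Why: Catalytic asymmetric Diels–Alder reaction of a 1-amino-3-siloxy diene with a 2-substituted enal, in which the amino-bearing terminus bonds to the formyl-bearing carbon, suprafacial addition to the (E)-enal makes formyl and 3-oxobutyl trans (C10 and C5), the chiral trivalent chromium Lewis acid selects the enal face, and acetyl chloride then removes silyl group and amine to give the enone.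

Step 3
Reactants: 6 (1R,6S)-1-methyl-4-oxo-6-(3-oxobutyl)cyclohex-2-ene-1-carbaldehyde
Product: 7 (4S,5S)-4-methyl-5-(3-oxobutyl)-4-[(E)-2-(4,4,5,5-tetramethyl-1,3,2-dioxaborolan-2-yl)ethenyl]cyclohex-2-en-1-one
Conditions: Cl2CHBpin, CrCl2, LiI, THF, 25 °C
Reagents that add atoms: 2-(dichloromethyl)-4,4,5,5-tetramethyl-1,3,2-dioxaborolane, ClC(Cl)B1OC(C)(C)C(C)(C)O1
Why: Takai–Utimoto borylative olefination with the geminal dichromium reagent is selective for the aldehyde over ketone and enone and should give the (E)-alkenyl boronate, with no stereocentre at risk because the formyl carbon has no α-hydrogen.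

Step 4
Reactants: 8 prop-2-yn-1-ol
Product: 10 (Z)-3-iodo-2-methylprop-2-en-1-ol, via alkenylmagnesium chelate 9 (not isolated)
Conditions: MeMgBr (3 equiv), CuI (10 mol %), THF, −10 → 25 °C; then I2, −20 °C; aq NH4Cl
Reagents that add atoms: methylmagnesium bromide, C[Mg]Br; iodine, II
Why: Copper-catalysed anti-carbomagnesiation of the propargylic alkoxide gives the five-membered magnesium chelate, and iodinolysis with retention gives the alkene with iodine cis to CH2OH.

Step 5
Reactants: 10 (Z)-3-iodo-2-methylprop-2-en-1-ol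
Product: 11 (Z)-{[(3-iodo-2-methylprop-2-en-1-yl)oxy]methyl}benzene
Conditions: NaH, BnBr, Bu4NI (cat.), THF, 0 → 25 °C
Reagents that add atoms: benzyl bromide, BrCc1ccccc1
Why: Williamson ether synthesis on the primary allylic alcohol leaves the vinyl iodide and its geometry untouched.

Step 6
Reactants: 7 (4S,5S)-alkenyl boronate; 11 (Z)-{[(3-iodo-2-methylprop-2-en-1-yl)oxy]methyl}benzene
Product: 12 (4S,5S)-4-[(1E,3Z)-5-(benzyloxy)-4-methylpenta-1,3-dien-1-yl]-4-methyl-5-(3-oxobutyl)cyclohex-2-en-1-one
Conditions: PdCl2(dppf) (5 mol %), K3PO4, THF/H2O, 25 °C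
Reagents that add atoms: none
Why: Suzuki–Miyaura coupling of two sp2 partners proceeds with retention at both alkenes and so should give the (1E,3Z)-diene, while the mild phosphate base leaves enone, methyl ketone and stereocentres alone.

Step 7
Reactants: 12 (4S,5S)-4-[(1E,3Z)-5-(benzyloxy)-4-methylpenta-1,3-dien-1-yl]-4-methyl-5-(3-oxobutyl)cyclohex-2-en-1-one
Product: 13 14-(benzyloxy)-8α,13-epoxy-15,18,19-trinorlabda-1,11-dien-3-one (5α-H, 9α-H, 10β-CH3, 8β-CH3, 13-CH3 cis to 8-CH3, 13-CH2OBn α)
Conditions: Me2AlCl (2.5 equiv), CH2Cl2 (0.01 M), −78 → −20 °C; 1 M HCl quench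
Reagents that add atoms: none
Why: Proposed new method: Me2AlCl complexation makes the C8 methyl ketone a heterodienophile for the tethered diene; C9 attacks the complexed carbonyl (C8–C9) while the aluminium-bound oxygen closes on C13 of the developing allyl cation (O–C13), a concerted but highly asynchronous [4+2] whose closest known relatives are the acid-catalysed oxa-Diels–Alder reactions of unactivated aldehydes with simple dienes and the Me2AlCl-promoted ene/Prins cyclisations of unsaturated ketones. Ring B closes by 6-exo-trig attack of C9 on the carbonyl carbon and ring C by 6-endo closure of oxygen on the allyl terminus, these being the two new σ-bonds of the cycloaddition. C9 is set by the C5/C10 centres through a chair-like ring B transition state fused trans to ring A with the dienyl group equatorial (H-9 anti to the C10 methyl). C8 is set by the tether-exo arrangement, with the bulky O–Al equatorial and the methyl axial, which gives the trans-fused oxadecalin; C13 is set by suprafacial addition across the diene, so the (3Z) geometry (CH2OBn inside) puts the C13 methyl cis to the C8 methyl. The step needs chemoselectivity for the side-chain ketone over the ring enone, and ring closure over proton loss: the enone is joined to the diene through one carbon and cannot reach it, and the aprotic, proton-scavenging Lewis acid disfavours elimination and diene protonation.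

Step 8
Reactants: 13 tricyclic dihydropyran enone
Product: 14 14-(benzyloxy)-8α,13-epoxy-15-norlabda-1,11-dien-3-one (stereocentres as in 13)
Conditions: KOtBu (3 equiv), MeI (excess), THF/t-BuOH, 0 → 25 °C
Reagents that add atoms: iodomethane, CI
Why: Exhaustive enolate alkylation, in which C4 is the only enolisable position of the enone (C2 is vinylic and the γ-carbon C10 is quaternary), so both methyl groups should go to C4 and no stereocentre is formed.

Step 9
Reactants: 14 gem-dimethyl dienone benzyl ether
Product: 15 14-hydroxy-8α,13-epoxy-15-norlabdan-3-one (5α-H, 9α-H, 10β-CH3, 8β-CH3, 13-CH3 cis to 8-CH3)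
Conditions: H2 (1 atm), 10% Pd/C, EtOAc, 25 °C
Reagents that add atoms: none
Why: Heterogeneous catalytic hydrogenation should saturate C11=C12 and C1=C2 and hydrogenolyse the benzyl ether in one operation, creating no new stereocentre and leaving the hindered C3 ketone.

Step 10
Reactants: 15 keto alcohol
Product: 16 8α,13-epoxy-3-oxo-15-norlabdan-14-al
Conditions: Dess–Martin periodinane, NaHCO3, CH2Cl2, 25 °C
Reagents that add atoms: none
Why: Dess–Martin oxidation of the neopentyl-type primary alcohol gives an aldehyde with no α-hydrogen, so C13 cannot epimerise.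

Step 11
Reactants: 16 keto aldehyde
Product: 17 (5R,8R,9R,10S,13R)-8,13-epoxylabd-14-en-3-one
Conditions: Ph3PCH3Br, KOtBu, THF, 0 °C (1.2 equiv ylide)
Reagents that add atoms: methyltriphenylphosphonium bromide, C[P+](c1ccccc1)(c1ccccc1)c1ccccc1.[Br-]
Why: Wittig methylenation is much faster at the aldehyde than at the C3 ketone flanked by the gem-dimethyl group, so a small excess of ylide at low temperature should give the C13 vinyl group without touching ring A.

Step 12
Reactants: 17 (5R,8R,9R,10S,13R)-8,13-epoxylabd-14-en-3-one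
Product: 19 (5R,8R,9R,10S,13R)-8,13-epoxy-2,3-secolabd-14-ene-2,3-dioic acid, via diosphenol 18 (not isolated)
Conditions: KOtBu, O2, t-BuOH, 25 °C; then 30% H2O2, aq NaOH, 50 °C; HCl work-up
Reagents that add atoms: dioxygen, O=O; hydrogen peroxide, OO
Why: Base-mediated autoxidation of a ketone that can enolise only towards C2 gives the 2,3-diketone as its enol, and alkaline H2O2 cleaves the C2–C3 bond of the 1,2-dicarbonyl in a Baeyer–Villiger-type fragmentation to the two acids, while the vinyl group (no allylic hydrogen) and the ethers are inert and no stereocentre is touched.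

**Compound list**
1 | 6-methylhept-5-en-2-one | CC(=O)CCC=C(C)C | starting material
2 | (E)-7-hydroxy-6-methylhept-5-en-2-one | CC(=O)CC/C=C(C)/CO | intermediate
3 | (E)-2-methyl-6-oxohept-2-enal | CC(=O)CC/C=C(C)/C=O | intermediate
4 | (E)-3-(tert-butyldimethylsilyloxy)-N,N-dimethylbuta-1,3-dien-1-amine | CN(C)/C=C/C(=C)O[Si](C)(C)C(C)(C)C | starting material
5 | (1R,2S,6S)-4-(tert-butyldimethylsilyloxy)-2-(dimethylamino)-1-methyl-6-(3-oxobutyl)cyclohex-3-ene-1-carbaldehyde | O=C[C@@]1(C)[C@@H](N(C)C)C=C(O[Si](C)(C)C(C)(C)C)C[C@@H]1CCC(C)=O | intermediate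
6 | (1R,6S)-1-methyl-4-oxo-6-(3-oxobutyl)cyclohex-2-ene-1-carbaldehyde | O=C[C@@]1(C)C=CC(=O)C[C@@H]1CCC(C)=O | intermediate
7 | (4S,5S)-4-methyl-5-(3-oxobutyl)-4-[(E)-2-(4,4,5,5-tetramethyl-1,3,2-dioxaborolan-2-yl)ethenyl]cyclohex-2-en-1-one | CC1(C)OB(/C=C/[C@@]2(C)C=CC(=O)C[C@@H]2CCC(C)=O)OC1(C)C | intermediate
8 | prop-2-yn-1-ol | C#CCO | starting material
9 | (Z)-bromomagnesium 3-(bromomagnesio)-2-methylprop-2-en-1-olate | C/C(CO[Mg]Br)=C/[Mg]Br | intermediate
10 | (Z)-3-iodo-2-methylprop-2-en-1-ol | C/C(CO)=C/I | intermediate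
11 | (Z)-{[(3-iodo-2-methylprop-2-en-1-yl)oxy]methyl}benzene | C/C(COCc1ccccc1)=C/I | intermediate
12 | (4S,5S)-4-[(1E,3Z)-5-(benzyloxy)-4-methylpenta-1,3-dien-1-yl]-4-methyl-5-(3-oxobutyl)cyclohex-2-en-1-one | c1ccccc1COC/C(C)=C\C=C\[C@@]2(C)C=CC(=O)C[C@@H]2CCC(C)=O | intermediate
13 | 14-(benzyloxy)-8α,13-epoxy-15,18,19-trinorlabda-1,11-dien-3-one (5α-H, 9α-H, 10β-CH3, 8β-CH3, 13-CH3 cis to 8-CH3) | c1ccccc1COC[C@@]3(C)C=C[C@@H]2[C@@]4(C)C=CC(=O)C[C@@H]4CC[C@@]2(C)O3 | intermediate
14 | 14-(benzyloxy)-8α,13-epoxy-15-norlabda-1,11-dien-3-one (same stereocentres) | c1ccccc1COC[C@@]3(C)C=C[C@@H]2[C@@]4(C)C=CC(=O)C(C)(C)[C@@H]4CC[C@@]2(C)O3 | intermediate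
15 | 14-hydroxy-8α,13-epoxy-15-norlabdan-3-one (same stereocentres) | OC[C@@]3(C)CC[C@@H]2[C@@]4(C)CCC(=O)C(C)(C)[C@@H]4CC[C@@]2(C)O3 | intermediate
16 | 8α,13-epoxy-3-oxo-15-norlabdan-14-al (same stereocentres) | O=C[C@@]3(C)CC[C@@H]2[C@@]4(C)CCC(=O)C(C)(C)[C@@H]4CC[C@@]2(C)O3 | intermediate
17 | (5R,8R,9R,10S,13R)-8,13-epoxylabd-14-en-3-one | C=C[C@@]3(C)CC[C@@H]2[C@@]4(C)CCC(=O)C(C)(C)[C@@H]4CC[C@@]2(C)O3 | intermediate
18 | 2-hydroxy-8α,13-epoxylabda-1,14-dien-3-one (diosphenol; stereocentres as in 17) | C=C[C@@]3(C)CC[C@@H]2[C@@]4(C)C=C(O)C(=O)C(C)(C)[C@@H]4CC[C@@]2(C)O3 | intermediate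
19 | (5R,8R,9R,10S,13R)-8,13-epoxy-2,3-secolabd-14-ene-2,3-dioic acid | C=C[C@@]1(C)CC[C@@H]2[C@@](C)(CC(=O)O)[C@H](C(C)(C)C(=O)O)CC[C@@]2(C)O1 | target

**Step count**
Total steps: 12. Longest linear sequence: 10 steps (1, 2, 3, 6, 7, 8, 9, 10, 11, 12).

**Steps most likely to fail**

Step 7 (the proposed new method). After C8–C9 bond formation the allyl cation may lose a proton instead of closing on oxygen, and exo/endo control may be poor, giving the cis-fused ring junction or the C13 epimer. The fallback uses known chemistry, sets out from 6 and returns at 17.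
- Wittig olefination of 6 with (2-trimethylsilylethylidene)triphenylphosphorane would give the allylsilane F1.
- TiCl4-mediated intramolecular Hosomi–Sakurai addition to the side-chain ketone closes ring B and would give the vinyl carbinol F2.
- α′-Dimethylation (LDA, MeI, twice) would give the gem-dimethyl enone F3, and conjugate reduction with [(Ph3P)CuH]6 the saturated ketone F4.
- Hydroboration of the vinyl group with 9-BBN gives the alkylborane F5, and B-alkyl Suzuki–Miyaura coupling with (E)-3-iodobut-2-en-1-yl acetate would give the allylic acetate F6.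
- Intramolecular allylic etherification of F6 by the tertiary alcohol, catalysed by zerovalent palladium (Pd(PPh3)4), forms O–C13 and rejoins the route at 17.

Step 2. The aldehyde carbonyl may undergo a competing hetero-Diels–Alder reaction, the trisubstituted enal may react slowly, and facial selectivity may be insufficient. The fallback sets out from 3 and returns at 6. A Diels–Alder reaction with 2-(triisopropylsilyloxy)buta-1,3-diene under a triflimide-activated chiral oxazaborolidinium catalyst would give the silyl enol ether F7. Saegusa–Ito oxidation (Pd(OAc)2, MeCN) then introduces the C1=C2 double bond on the side fixed by the enol ether and gives 6.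

Step 12. The 1,2-dicarbonyl may ring-contract under base (benzilic acid type), and cleavage may be incomplete or over-run. The fallback sets out from 17 and returns at 19. Kinetic enolisation (LDA, TMSCl) would give the silyl enol ether F8. Rubottom oxidation (dimethyldioxirane, then dilute acid) would give the 2α-hydroxy ketone F9. NaIO4 cleavage would give the aldehyde acid F10, and Pinnick oxidation (NaClO2, NaH2PO4, 2-methylbut-2-ene) gives 19.

**Further compounds**
F1 | step 7 | trans-4-methyl-5-(3-oxobutyl)-4-[(Z)-3-(trimethylsilyl)prop-1-enyl]cyclohex-2-en-1-one (centres as in 6) | C[Si](C)(C)C/C=C\[C@@]1(C)C=CC(=O)C[C@@H]1CCC(C)=O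
F2 | step 7 | bicyclic vinyl carbinol: 8α-hydroxy-8β-methyl-9β-vinyl ring B fused trans to the ring A enone (9α-H, 10β-CH3, 5α-H) | C=C[C@@H]1[C@@]2(C)C=CC(=O)C[C@@H]2CC[C@@]1(C)O
F3 | step 7 | 4,4-dimethyl derivative of F2 | C=C[C@@H]1[C@@]2(C)C=CC(=O)C(C)(C)[C@@H]2CC[C@@]1(C)O
F4 | step 7 | 1,2-dihydro derivative of F3 (saturated C3 ketone) | C=C[C@@H]1[C@@]2(C)CCC(=O)C(C)(C)[C@@H]2CC[C@@]1(C)O
F5 | step 7 | B-alkyl-9-borabicyclo[3.3.1]nonane from hydroboration of F4 at C12 | C1CCC2CCCC1B2CC[C@@H]1[C@@]3(C)CCC(=O)C(C)(C)[C@@H]3CC[C@@]1(C)O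
F6 | step 7 | (13E)-15-acetoxy-8α-hydroxylabd-13-en-3-one | CC(=O)OC/C=C(\C)CC[C@@H]1[C@@]2(C)CCC(=O)C(C)(C)[C@@H]2CC[C@@]1(C)O
F7 | step 2 | (1S,6S)-1-methyl-6-(3-oxobutyl)-4-(triisopropylsilyloxy)cyclohex-3-ene-1-carbaldehyde | O=C[C@@]1(C)CC=C(O[Si](C(C)C)(C(C)C)C(C)C)C[C@@H]1CCC(C)=O
F8 | step 12 | 3-(trimethylsilyloxy)-8α,13-epoxylabda-2,14-diene (centres as in 17) | C=C[C@@]3(C)CC[C@@H]2[C@@]4(C)CC=C(O[Si](C)(C)C)C(C)(C)[C@@H]4CC[C@@]2(C)O3
F9 | step 12 | 2α-hydroxy-8α,13-epoxylabd-14-en-3-one | C=C[C@@]3(C)CC[C@@H]2[C@@]4(C)C[C@@H](O)C(=O)C(C)(C)[C@@H]4CC[C@@]2(C)O3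
F10 | step 12 | 8α,13-epoxy-2-oxo-2,3-secolabd-14-en-3-oic acid | C=C[C@@]1(C)CC[C@@H]2[C@@](C)(CC=O)[C@H](C(C)(C)C(=O)O)CC[C@@]2(C)O1
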